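**Plan**
- Retrosynthesis: the six hydroxyls are masked as benzyl ethers, then ring C of the upper flavan unit is cut in one operation at O1–C2, C2–C3 and the interflavan bond C4–C8 (C8 of the lower unit).
- Enabling feature: ring C is a 2,4-trans-2,4-diarylchroman. O1–C2 is the trace of a phenol and an aldehyde, C3–C4 the trace of a vinyl group, and C4 is a benzylic carbon ortho to O1 and para to the 7-oxygen of ring A, so its cation is well stabilised.
- The cut leaves three pieces: 5-(benzyloxy)-2-vinylphenol (ring A, C3, C4), 4-(benzyloxy)benzaldehyde (C2, ring B) and tetra-O-benzyl-(−)-epiafzelechin (rings D, E, F).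
- Forward: Wittig methylenation and perbenzylation give the two prepared components, a three-component Prins/Friedel–Crafts cascade closes ring C and joins the flavan units, and hydrogenolysis releases the target.
- Stereochemistry: C2 and C3 of the lower unit (R,R) come from the chiral pool. C2 of the upper unit (S) comes from the chiral counter-anion of a confined Brønsted acid. C4 (R) comes from pseudoaxial capture of the flavan-4-yl cation anti to the 2-aryl group.

Key step: step 3

Assumption: the sense of induction of the confined acid cannot be predicted, so the catalyst antipode that gives the (2S)-chroman is chosen in a test run with both antipodes (both are accessible from (R)- or (S)-BINOL); (−)-epiafzelechin, (2R,3R), is taken as purchasable chiral-pool material.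

**Step 1**
Reactants: 1 4-(benzyloxy)-2-hydroxybenzaldehyde
Product: 2 5-(benzyloxy)-2-vinylphenol
Conditions: Ph3PCH3Br (2.5 equiv), KOtBu (2.5 equiv), THF, 0 °C to rt; aq. NH4Cl; concentrated cold with a trace of BHT and stored at −20 °C
Reagents that add atoms: methyltriphenylphosphonium bromide, C[P+](c1ccccc1)(c1ccccc1)c1ccccc1.[Br-]
Why: Wittig olefination, in which the first equivalent of base or ylide only deprotonates the phenol and the second methylenates the aldehyde to the terminal alkene, with no stereochemical issue.

**Step 2**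
Reactants: 3 (−)-epiafzelechin
Product: 4 tetra-O-benzyl-(−)-epiafzelechin
Conditions: NaH (6 equiv), BnBr (6 equiv), n-Bu4NI (cat.), DMF, −20 °C to rt
Reagents that add atoms: benzyl bromide, BrCc1ccccc1
Why: Williamson ether synthesis, in which the three phenoxides and the secondary alkoxide are O-benzylated at low temperature and no bond to C2 or C3 is broken, so the (2R,3R) configuration is kept.

**Step 3**
Reactants: 2 5-(benzyloxy)-2-vinylphenol; 5 4-(benzyloxy)benzaldehyde; 4 tetra-O-benzyl-(−)-epiafzelechin
Product: 8 hexa-O-benzyl ether of the target, via O-aryl oxocarbenium ion 6 (not isolated), via flavan-4-yl cation 7 (not isolated)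
Conditions: confined chiral imidodiphosphorimidate acid (two 3,3'-bis[3,5-bis(trifluoromethyl)phenyl]-BINOL units on a P(=NSO2CF3)–NH–P(=NSO2CF3) core, 5 mol%), 5 Å molecular sieves, CHCl3, −40 °C; 2 (1.0 equiv) added over 6 h to 5 (1.5 equiv) and 4 (2.0 equiv); Et3N quench
Reagents that add atoms: none
Why: Proposed new method: the acid condenses phenol 2 with aldehyde 5 (water taken up by the sieves) to the O-aryl oxocarbenium ion 6, paired with the chiral imidodiphosphorimidate anion; the electron-rich vinyl terminus attacks the oxocarbenium carbon in a 6-endo-trig Prins closure (formally a 6π oxonia-electrocyclisation) that forms C2–C3 and ring C and leaves the flavan-4-yl cation 7, stabilised by O1 (ortho) and the 7-benzyloxy group (para), and C8 of ring D of 4 then captures C4 in a Friedel–Crafts alkylation. The closest known reaction types are Prins cyclisation/Friedel–Crafts cascades of homoallylic alcohols with aldehydes and arenes, Prins cyclisations under confined imidodiphosphorimidate acids, chiral-anion-controlled additions to benzopyrylium (O-aryl oxocarbenium) ions, and the C4 arylation of flavan-4-yl cations. The C2 stereocentre (S) is set in the ring closure by the confined chiral counter-anion, which shields one face of the oxocarbenium carbon, and C4 (R) is set by substrate control, because the half-chair cation with its 2-aryl group equatorial is attacked pseudoaxially on the face anti to that group, giving the 2,4-trans chroman. The step needs chemoselectivity for acetalisation over protonation of the styrene, which slow addition of 2 to excess 5 and 4 at low temperature over sieves should secure, and regioselectivity for C8 over C6 of ring D, which follows from the 5,7-dibenzyloxy pattern (C6 lies between two benzyloxy groups, C8 between one and the ring oxygen) as in couplings of flavan-4-yl cations to protected flavan-3-ols. Because 4 is enantiopure, any leakage of facial control at C2 appears as a diastereomer of 8 and should be removable by chromatography.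

**Step 4**
Reactants: 8 hexa-O-benzyl ether of the target
Product: 9 target, (2S)-4',7-dihydroxyflavan-(4β→8)-(−)-epiafzelechin
Conditions: H2 (1 atm), Pd(OH)2/C, THF/MeOH 1:1, rt; filtration under argon
Reagents that add atoms: none
Why: Hydrogenolysis of benzyl ethers over Pd(OH)2/C under neutral conditions at ambient pressure should cleave the five aryl and one alkyl O-benzyl bonds while the cyclic benzylic C2–O1 ethers of rings C and F and the C4–C8 bond, which are much slower to cleave, stay intact, so no stereocentre is touched.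

**Compound list**
1 | 4-(benzyloxy)-2-hydroxybenzaldehyde | O=Cc1ccc(OCc2ccccc2)cc1O | starting material
2 | 5-(benzyloxy)-2-vinylphenol | C=Cc1ccc(OCc2ccccc2)cc1O | intermediate
3 | (−)-epiafzelechin, (2R,3R)-2-(4-hydroxyphenyl)chroman-3,5,7-triol | O[C@@H]1Cc2c(O)cc(O)cc2O[C@@H]1c1ccc(O)cc1 | starting material
4 | tetra-O-benzyl-(−)-epiafzelechin, (2R,3R)-3,5,7-tris(benzyloxy)-2-[4-(benzyloxy)phenyl]chroman | O(Cc1ccccc1)[C@@H]1Cc2c(OCc3ccccc3)cc(OCc3ccccc3)cc2O[C@@H]1c1ccc(OCc2ccccc2)cc1 | intermediate
5 | 4-(benzyloxy)benzaldehyde | O=Cc1ccc(OCc2ccccc2)cc1 | starting material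
6 | O-aryl oxocarbenium ion, [4-(benzyloxy)benzylidene][5-(benzyloxy)-2-vinylphenyl]oxonium (ion pair with the chiral imidodiphosphorimidate) | C=Cc1ccc(OCc2ccccc2)cc1[O+]=Cc1ccc(OCc2ccccc2)cc1 | intermediate (not isolated)
7 | flavan-4-yl cation, (2S)-7-(benzyloxy)-2-[4-(benzyloxy)phenyl]chroman-4-ylium | c1ccccc1COc1ccc([C@@H]2C[CH+]c3ccc(OCc4ccccc4)cc3O2)cc1 | intermediate (not isolated)
8 | hexa-O-benzyl ether of the target, (2R,3R)-3,5,7-tris(benzyloxy)-8-[(2S,4R)-7-(benzyloxy)-2-[4-(benzyloxy)phenyl]chroman-4-yl]-2-[4-(benzyloxy)phenyl]chroman | c1ccccc1COc1ccc([C@@H]2C[C@@H](c3c(OCc4ccccc4)cc(OCc4ccccc4)c4c3O[C@H](c3ccc(OCc5ccccc5)cc3)[C@H](OCc3ccccc3)C4)c3ccc(OCc4ccccc4)cc3O2)cc1 | intermediate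
9 | target, (2R,3R)-8-[(2S,4R)-7-hydroxy-2-(4-hydroxyphenyl)chroman-4-yl]-2-(4-hydroxyphenyl)chroman-3,5,7-triol | Oc1ccc([C@@H]2C[C@@H](c3c(O)cc(O)c4c3O[C@H](c3ccc(O)cc3)[C@H](O)C4)c3ccc(O)cc3O2)cc1 | target

**Step count**
Total steps: 4. Longest linear sequence: 3 steps (1 → 2 → 8 → 9, or 3 → 4 → 8 → 9).

**Steps most likely to fail**

Step 3. The cascade may be diverted in several ways:
- protonation of the electron-rich styrene, followed by hydroarylation or oligomerisation;
- direct hydroxyalkylation of ring D by the activated aldehyde;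
- insufficient facial control at C2, or capture of the cation on the wrong face or at C6.

The fallback reaches the same cation by known flavan-4-ol chemistry and sets out from aldehyde 5. Claisen–Schmidt condensation of 5 with commercial 1-[4-(benzyloxy)-2-hydroxyphenyl]ethanone (KOH, EtOH) should give the 2'-hydroxychalcone F1. Oxa-Michael cyclisation (NaOAc, EtOH, reflux) should give the racemic 7-(benzyloxy)-2-[4-(benzyloxy)phenyl]chroman-4-one F2. Kinetic resolution by asymmetric transfer hydrogenation (RuCl(TsDPEN)(p-cymene), HCO2H/Et3N, the catalyst antipode that reduces the (2S)-ketone) should give the (2S,4S)-cis-flavan-4-ol F3, separated from unreacted (2R)-ketone. Ionisation of F3 with BF3·OEt2 in CH2Cl2 at −40 °C in the presence of 4 (Friedel–Crafts C4 arylation, pseudoaxial capture) comes back to the route at compound 8.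

Step 4. Slow cleavage of the secondary 3-O-benzyl ether may force long exposure, during which reductive opening of a benzylic C2–O1 bond or air oxidation of the free polyphenol on work-up may set in. The fallback changes the protecting group at O3 and sets out from compound 3. Phenol-selective benzylation (K2CO3, BnBr, DMF) should give 5,7,4'-tri-O-benzylepiafzelechin F4, and acetylation (Ac2O, pyridine, DMAP) its 3-O-acetate F5. F5 takes the place of 4 under the conditions of step 3 with 2 and 5 to give the 3-O-acetyl penta-O-benzyl dimer F6. Methanolysis (K2CO3, MeOH/THF) should give the penta-O-benzyl dimer with free 3-OH F7. A short hydrogenolysis (H2, Pd(OH)2/C) of the five fast-cleaving aryl benzyl ethers comes back to the route at compound 9.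

Step 1. The aldehyde is deactivated as its phenoxide, and the free vinylphenol may oligomerise under acid or radical initiation during isolation and storage. The fallback masks the phenol and sets out from compound 1. Silylation (TBSCl, imidazole, DMF) should give 4-(benzyloxy)-2-[(tert-butyldimethylsilyl)oxy]benzaldehyde F8. Wittig methylenation (Ph3PCH3Br, KOtBu, THF, one equivalent of ylide) should give the storable silyl ether [5-(benzyloxy)-2-vinylphenoxy](tert-butyl)dimethylsilane F9. Desilylation with TBAF/AcOH in THF at 0 °C just before use comes back to the route at compound 2.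

**Further compounds**
F1 | step 3 | (E)-1-[4-(benzyloxy)-2-hydroxyphenyl]-3-[4-(benzyloxy)phenyl]prop-2-en-1-one | O=C(/C=C/c1ccc(OCc2ccccc2)cc1)c1ccc(OCc2ccccc2)cc1O
F2 | step 3 | racemic 7-(benzyloxy)-2-[4-(benzyloxy)phenyl]chroman-4-one | O=C1CC(c2ccc(OCc3ccccc3)cc2)Oc2cc(OCc3ccccc3)ccc12
F3 | step 3 | (2S,4S)-7-(benzyloxy)-2-[4-(benzyloxy)phenyl]chroman-4-ol | c1ccccc1COc1ccc([C@@H]2C[C@H](O)c3ccc(OCc4ccccc4)cc3O2)cc1
F4 | step 4 | (2R,3R)-5,7-bis(benzyloxy)-2-[4-(benzyloxy)phenyl]chroman-3-ol | O[C@@H]1Cc2c(OCc3ccccc3)cc(OCc3ccccc3)cc2O[C@@H]1c1ccc(OCc2ccccc2)cc1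
F5 | step 4 | (2R,3R)-5,7-bis(benzyloxy)-2-[4-(benzyloxy)phenyl]chroman-3-yl acetate | CC(=O)O[C@@H]1Cc2c(OCc3ccccc3)cc(OCc3ccccc3)cc2O[C@@H]1c1ccc(OCc2ccccc2)cc1
F6 | step 4 | (2R,3R)-5,7-bis(benzyloxy)-8-[(2S,4R)-7-(benzyloxy)-2-[4-(benzyloxy)phenyl]chroman-4-yl]-2-[4-(benzyloxy)phenyl]chroman-3-yl acetate | c1ccccc1COc1ccc([C@@H]2C[C@@H](c3c(OCc4ccccc4)cc(OCc4ccccc4)c4c3O[C@H](c3ccc(OCc5ccccc5)cc3)[C@H](OC(C)=O)C4)c3ccc(OCc4ccccc4)cc3O2)cc1
F7 | step 4 | (2R,3R)-5,7-bis(benzyloxy)-8-[(2S,4R)-7-(benzyloxy)-2-[4-(benzyloxy)phenyl]chroman-4-yl]-2-[4-(benzyloxy)phenyl]chroman-3-ol | c1ccccc1COc1ccc([C@@H]2C[C@@H](c3c(OCc4ccccc4)cc(OCc4ccccc4)c4c3O[C@H](c3ccc(OCc5ccccc5)cc3)[C@H](O)C4)c3ccc(OCc4ccccc4)cc3O2)cc1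
F8 | step 1 | 4-(benzyloxy)-2-[(tert-butyldimethylsilyl)oxy]benzaldehyde | O=Cc1ccc(OCc2ccccc2)cc1O[Si](C)(C)C(C)(C)C
F9 | step 1 | [5-(benzyloxy)-2-vinylphenoxy](tert-butyl)dimethylsilane | C=Cc1ccc(OCc2ccccc2)cc1O[Si](C)(C)C(C)(C)C
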